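**Retrosynthetic overview**
- The orsellinate ester at O-7 is disconnected last (acylation of the C-7 tertiary alcohol, then desilylation of the phenols); the side-chain acetate is set just before.
- Ring A (pyran: C-1, O-2, C-3, C-4, C-4a, C-8a) is formed second, by copper-catalysed 6-endo-dig cycloisomerisation of a 2-alkynyl formyl vinylogous acid.
- Ring B (carbocycle: C-4a, C-5, C-6, C-7, C-8, C-8a) is formed first, by a [4+2] Claisen/vinylogous Dieckmann annulation that makes C-7–C-8 and C-5–C-6 in one operation. The enabling feature is that C-6/C-7, with the 7-methyl and O-7, is a lactic acid unit: C-7 is a quaternary carbinol between the C-6 and C-8 carbonyls, so ring B cannot aromatise. A lactate-derived dioxolanone therefore supplies nucleophilic C-7, electrophilic C-6 and a traceless tert-butyl acetal for stereocontrol.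
- The four-carbon partner (C-8, C-8a, C-4a, C-5, with C-1 masked as a dimethyl acetal and the enyne on C-4a) comes from an aldol/E1cB union of an ynone with methyl 3,3-dimethoxypropanoate.

Key step: step 6

Remark: C-1 to C-8a are the isochromene locants of the target (O-2 is the ring oxygen; the target is 7S). Compounds 13, 14, 15 and 17 are expected as 2E/2Z mixtures and are drawn 2E; this double bond becomes a single bond in the dienolate of step 6, so both isomers converge.

Step 1
Reactants: 1 (S)-lactic acid; 2 pivalaldehyde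
Product: 3 (2S,5S)-2-tert-butyl-5-methyl-1,3-dioxolan-4-one (cis)
Conditions: TsOH·H2O (cat.), H2SO4 (cat.), pentane, reflux, water separator; crystallisation from pentane/Et2O at −78 °C
Reagents that add atoms: none
Why: Acid-catalysed acetalisation with water removal should give mainly the cis dioxolanone, whose new acetal centre (2S) is induced by the lactate centre and which is obtained pure by low-temperature crystallisation.

Step 2
Reactants: 4 (2E)-pent-2-en-4-yn-1-ol
Product: 5 tert-butyldimethyl{[(2E)-pent-2-en-4-yn-1-yl]oxy}silane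
Conditions: TBSCl, imidazole, CH2Cl2, 0 °C to rt
Reagents that add atoms: tert-butyldimethylsilyl chloride (TBSCl), CC(C)(C)[Si](C)(C)Cl
Why: Silyl ether formation on a primary alcohol is routine and masks the hydroxyl through the basic steps.

Step 3
Reactants: 5 tert-butyldimethyl{[(2E)-pent-2-en-4-yn-1-yl]oxy}silane; 6 N-methoxy-N-methylacetamide
Product: 8 (5E)-7-[(tert-butyldimethylsilyl)oxy]hept-5-en-3-yn-2-one, via lithium acetylide 7 (not isolated)
Conditions: n-BuLi, THF, −78 °C; then 6, −78 to 0 °C; aq. NH4Cl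
Reagents that add atoms: none
Why: Acylation of a lithium acetylide by an N-methoxy-N-methyl amide (Weinreb ketone synthesis) should stop at the ynone because the chelated tetrahedral adduct survives until work-up.

Step 4
Reactants: 8 (5E)-7-[(tert-butyldimethylsilyl)oxy]hept-5-en-3-yn-2-one; 9 methyl 3,3-dimethoxypropanoate
Product: 13 methyl (2E,6E)-7-[(tert-butyldimethylsilyl)oxy]-2-(dimethoxymethyl)-3-methylhepta-2,6-dien-4-ynoate, via lithium enolate 10 (not isolated), via lithium aldolate 11 (not isolated), via tertiary acetate 12 (not isolated)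
Conditions: 9, LiN(iPr)2 (commercial solution), THF, −78 °C; then 8, −78 °C; then Ac2O (3 equiv), −78 to 0 °C; then DBU, rt
Reagents that add atoms: none
Why: Aldol addition of the ester enolate to the ynone carbonyl, trapping of the tertiary aldolate as its acetate and DBU-mediated E1cB elimination through the ester enolate should place the new double bond in conjugation with the ester, the two transient stereocentres being destroyed.

Step 5
Reactants: 13 methyl (2E,6E)-7-[(tert-butyldimethylsilyl)oxy]-2-(dimethoxymethyl)-3-methylhepta-2,6-dien-4-ynoate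
Product: 15 (2E,6E)-7-[(tert-butyldimethylsilyl)oxy]-2-(dimethoxymethyl)-3-methylhepta-2,6-dien-4-ynoyl chloride, via potassium carboxylate 14 (not isolated)
Conditions: KOSiMe3, THF, rt; evaporation; then (COCl)2, DMF (cat.), CH2Cl2, 0 °C; filtration, evaporation, used at once
Reagents that add atoms: oxalyl chloride, ClC(=O)C(=O)Cl
Why: Nucleophilic demethylation of the hindered methyl ester by silanolate (anhydrous ester cleavage) and reaction of the carboxylate salt with oxalyl chloride give the acid chloride without free acid, so the acetal and the silyl ether should survive.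

Step 6
Reactants: 3 (2S,5S)-2-tert-butyl-5-methyl-1,3-dioxolan-4-one; 15 (2E,6E)-7-[(tert-butyldimethylsilyl)oxy]-2-(dimethoxymethyl)-3-methylhepta-2,6-dien-4-ynoyl chloride
Product: 18 (6R)-3-{(3E)-5-[(tert-butyldimethylsilyl)oxy]pent-3-en-1-yn-1-yl}-4-(dimethoxymethyl)-5,6-dihydroxy-6-methylcyclohexa-2,4-dien-1-one, via lithium enolate 16 (not isolated), via acyl dioxolanone 17 (not isolated)
Conditions: 3, LiN(iPr)2 (1.05 equiv), THF, −78 °C; then 15, −78 °C; then LiN(SiMe3)2 (2.2 equiv), −78 to −20 °C; cold 1 M HCl to pH 4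
Reagents that add atoms: none
Why: Proposed new method: enolate 16 should be C-acylated by 15 on the face opposite the tert-butyl group (Claisen-type acylation with self-regeneration of the lactate stereocentre) to give the non-enolisable β-keto lactone 17, whose γ-methyl (C-5) is then deprotonated by LiN(SiMe3)2 to a lithium dienolate that attacks the acetal-activated lactone carbonyl (C-6); the tetrahedral intermediate expels the hemiacetal alkoxide, which sheds pivalaldehyde to unveil the C-7 hydroxyl, and the product is withdrawn as its stabilised vinylogous-acid anion, which makes the sequence irreversible. The closest known reaction types are the acylation of dioxolanone enolates by acid chlorides, the opening of dioxolanones by carbanions with loss of the aldehyde (as in Dieckmann closures to tetronic acids) and the toluate-anion/ester [4+2] annulation to 1,3-dihydroxynaphthalenes; what is new is their fusion on a vinylogous (dienolate) donor. Ring B (C-4a, C-5, C-6, C-7, C-8, C-8a) closes by a 6-(enolendo)-exo-trig vinylogous Dieckmann condensation. The only stereocentre, C-7, is fixed in the first bond formation by the acetal tert-butyl group (electrophile anti to it, overall retention relative to (S)-lactic acid) and cannot epimerise afterwards because it is quaternary. The step needs C- over O-acylation and acyl substitution over conjugate addition, which the acid chloride should secure, and deprotonation at C-5 only, which follows from C-7 carrying no hydrogen; the productive dienolate geometry (C-7 syn to C-4a) should be favoured by lithium chelation between the enolate oxygen and the C-1 acetal.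

Step 7
Reactants: 18 (6R)-3-{(3E)-5-[(tert-butyldimethylsilyl)oxy]pent-3-en-1-yn-1-yl}-4-(dimethoxymethyl)-5,6-dihydroxy-6-methylcyclohexa-2,4-dien-1-one
Product: 19 (3R)-2,3-dihydroxy-6-[(3E)-5-hydroxypent-3-en-1-yn-1-yl]-3-methyl-4-oxocyclohexa-1,5-diene-1-carbaldehyde
Conditions: 1 M aq. HCl, THF, 0 °C to rt
Reagents that add atoms: water, O
Why: Acid-catalysed acetal hydrolysis (through an oxocarbenium ion stabilised by the dienol) and protodesilylation of the primary silyl ether should occur under the same mild aqueous acid, leaving the quaternary C-7 untouched.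

Step 8
Reactants: 19 (3R)-2,3-dihydroxy-6-[(3E)-5-hydroxypent-3-en-1-yn-1-yl]-3-methyl-4-oxocyclohexa-1,5-diene-1-carbaldehyde
Product: 20 (7S)-7-hydroxy-3-[(1E)-3-hydroxyprop-1-en-1-yl]-7-methyl-6H-isochromene-6,8(7H)-dione
Conditions: CuI (10 mol %), iPr2NEt, CH2Cl2/MeCN, rt
Reagents that add atoms: none
Why: Copper-catalysed 6-endo-dig cycloisomerisation (attack of the formyl oxygen on the copper-activated alkyne, then protodemetalation), a reaction type established for alkynyl formyl vinylogous acids of this kind, should close ring A and give the neutral 6,8-dione.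

Step 9
Reactants: 20 (7S)-7-hydroxy-3-[(1E)-3-hydroxyprop-1-en-1-yl]-7-methyl-6H-isochromene-6,8(7H)-dione
Product: 21 (2E)-3-[(7S)-7-hydroxy-7-methyl-6,8-dioxo-7,8-dihydro-6H-isochromen-3-yl]prop-2-en-1-yl acetate
Conditions: Ac2O (1.2 equiv), pyridine, CH2Cl2, 0 °C
Reagents that add atoms: acetic anhydride, CC(=O)OC(C)=O
Why: Acetylation (O-acylation) of the primary allylic alcohol should be far faster than that of the hindered tertiary C-7 hydroxyl when no acyl-transfer catalyst is present.

Step 10
Reactants: 22 orsellinic acid (2,4-dihydroxy-6-methylbenzoic acid)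
Product: 23 tert-butyldimethylsilyl 2,4-bis[(tert-butyldimethylsilyl)oxy]-6-methylbenzoate
Conditions: TBSCl (3.5 equiv), imidazole, DMF, rt to 40 °C; non-aqueous work-up
Reagents that add atoms: tert-butyldimethylsilyl chloride (TBSCl), CC(C)(C)[Si](C)(C)Cl
Why: Exhaustive silylation (silyl ether and silyl ester formation) protects both phenols and gives a silyl ester that can be converted directly into the acid chloride.

Step 11
Reactants: 23 tert-butyldimethylsilyl 2,4-bis[(tert-butyldimethylsilyl)oxy]-6-methylbenzoate; 21 (2E)-3-[(7S)-7-hydroxy-7-methyl-6,8-dioxo-7,8-dihydro-6H-isochromen-3-yl]prop-2-en-1-yl acetate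
Product: 25 (7S)-3-[(1E)-3-acetoxyprop-1-en-1-yl]-7-methyl-6,8-dioxo-7,8-dihydro-6H-isochromen-7-yl 2,4-bis[(tert-butyldimethylsilyl)oxy]-6-methylbenzoate, via acid chloride 24 (not isolated)
Conditions: 23, (COCl)2, DMF (cat.), CH2Cl2, 0 °C to rt, evaporation; then 21, Et3N, DMAP, CH2Cl2, 0 °C to rt
Reagents that add atoms: none
Why: Conversion of the silyl ester into the acid chloride under neutral conditions followed by DMAP-mediated esterification of the C-7 hydroxyl, whose acidity as an α-hydroxy-β-diketone should aid acyl transfer, gives the hindered ester without touching the stereocentre.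

Step 12
Reactants: 25 (7S)-3-[(1E)-3-acetoxyprop-1-en-1-yl]-7-methyl-6,8-dioxo-7,8-dihydro-6H-isochromen-7-yl 2,4-bis[(tert-butyldimethylsilyl)oxy]-6-methylbenzoate
Product: 26 (7S)-3-[(1E)-3-acetoxyprop-1-en-1-yl]-7-methyl-6,8-dioxo-7,8-dihydro-6H-isochromen-7-yl 2,4-dihydroxy-6-methylbenzoate (target)
Conditions: HF·pyridine, pyridine, THF, 0 °C to rt
Reagents that add atoms: none
Why: Fluoride-mediated desilylation of the two aryl silyl ethers under buffered, weakly acidic conditions should leave the allylic acetate, the aryl ester and the azaphilone chromophore intact.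

**Compound list**
1 | (S)-lactic acid | C[C@H](O)C(=O)O | starting material
2 | pivalaldehyde | CC(C)(C)C=O | starting material
3 | (2S,5S)-2-tert-butyl-5-methyl-1,3-dioxolan-4-one (cis) | O=C1O[C@@H](C(C)(C)C)O[C@H]1C | intermediate
4 | (2E)-pent-2-en-4-yn-1-ol | OC/C=C/C#C | starting material
5 | tert-butyldimethyl{[(2E)-pent-2-en-4-yn-1-yl]oxy}silane | C#C/C=C/CO[Si](C)(C)C(C)(C)C | intermediate
6 | N-methoxy-N-methylacetamide | CC(=O)N(C)OC | starting material
7 | lithium acetylide of 5 | [Li+].[C-]#C/C=C/CO[Si](C)(C)C(C)(C)C | intermediate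
8 | (5E)-7-[(tert-butyldimethylsilyl)oxy]hept-5-en-3-yn-2-one | CC(=O)C#C/C=C/CO[Si](C)(C)C(C)(C)C | intermediate
9 | methyl 3,3-dimethoxypropanoate | COC(=O)CC(OC)OC | starting material
10 | lithium enolate of 9 | [Li+].[O-]C(OC)=CC(OC)OC | intermediate
11 | lithium alkoxide of methyl (6E)-7-[(tert-butyldimethylsilyl)oxy]-2-(dimethoxymethyl)-3-hydroxy-3-methylhept-6-en-4-ynoate (diastereomers at C-2 and C-3 not controlled) | [Li+].[O-]C(C)(C#C/C=C/CO[Si](C)(C)C(C)(C)C)C(C(OC)OC)C(=O)OC | intermediate
12 | methyl (6E)-3-acetoxy-7-[(tert-butyldimethylsilyl)oxy]-2-(dimethoxymethyl)-3-methylhept-6-en-4-ynoate (diastereomers not controlled) | CC(=O)OC(C)(C#C/C=C/CO[Si](C)(C)C(C)(C)C)C(C(OC)OC)C(=O)OC | intermediate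
13 | methyl (2E,6E)-7-[(tert-butyldimethylsilyl)oxy]-2-(dimethoxymethyl)-3-methylhepta-2,6-dien-4-ynoate | COC(=O)/C(=C(\C)C#C/C=C/CO[Si](C)(C)C(C)(C)C)C(OC)OC | intermediate
14 | potassium (2E,6E)-7-[(tert-butyldimethylsilyl)oxy]-2-(dimethoxymethyl)-3-methylhepta-2,6-dien-4-ynoate | [K+].[O-]C(=O)/C(=C(\C)C#C/C=C/CO[Si](C)(C)C(C)(C)C)C(OC)OC | intermediate
15 | (2E,6E)-7-[(tert-butyldimethylsilyl)oxy]-2-(dimethoxymethyl)-3-methylhepta-2,6-dien-4-ynoyl chloride | ClC(=O)/C(=C(\C)C#C/C=C/CO[Si](C)(C)C(C)(C)C)C(OC)OC | intermediate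
16 | lithium (2S)-2-tert-butyl-5-methyl-1,3-dioxol-4-olate (enolate of 3) | [Li+].[O-]C1=C(C)O[C@H](C(C)(C)C)O1 | intermediate
17 | (2S,5R)-2-tert-butyl-5-{(2E,6E)-7-[(tert-butyldimethylsilyl)oxy]-2-(dimethoxymethyl)-3-methylhepta-2,6-dien-4-ynoyl}-5-methyl-1,3-dioxolan-4-one | O=C1O[C@@H](C(C)(C)C)O[C@]1(C)C(=O)/C(=C(\C)C#C/C=C/CO[Si](C)(C)C(C)(C)C)C(OC)OC | intermediate
18 | (6R)-3-{(3E)-5-[(tert-butyldimethylsilyl)oxy]pent-3-en-1-yn-1-yl}-4-(dimethoxymethyl)-5,6-dihydroxy-6-methylcyclohexa-2,4-dien-1-one | COC(OC)C1=C(O)[C@@](C)(O)C(=O)C=C1C#C/C=C/CO[Si](C)(C)C(C)(C)C | intermediate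
19 | (3R)-2,3-dihydroxy-6-[(3E)-5-hydroxypent-3-en-1-yn-1-yl]-3-methyl-4-oxocyclohexa-1,5-diene-1-carbaldehyde | O=CC1=C(O)[C@@](C)(O)C(=O)C=C1C#C/C=C/CO | intermediate
20 | (7S)-7-hydroxy-3-[(1E)-3-hydroxyprop-1-en-1-yl]-7-methyl-6H-isochromene-6,8(7H)-dione | OC/C=C/C1=CC2=CC(=O)[C@](C)(O)C(=O)C2=CO1 | intermediate
21 | (2E)-3-[(7S)-7-hydroxy-7-methyl-6,8-dioxo-7,8-dihydro-6H-isochromen-3-yl]prop-2-en-1-yl acetate | CC(=O)OC/C=C/C1=CC2=CC(=O)[C@](C)(O)C(=O)C2=CO1 | intermediate
22 | orsellinic acid (2,4-dihydroxy-6-methylbenzoic acid) | Cc1cc(O)cc(O)c1C(=O)O | starting material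
23 | tert-butyldimethylsilyl 2,4-bis[(tert-butyldimethylsilyl)oxy]-6-methylbenzoate | Cc1cc(O[Si](C)(C)C(C)(C)C)cc(O[Si](C)(C)C(C)(C)C)c1C(=O)O[Si](C)(C)C(C)(C)C | intermediate
24 | 2,4-bis[(tert-butyldimethylsilyl)oxy]-6-methylbenzoyl chloride | Cc1cc(O[Si](C)(C)C(C)(C)C)cc(O[Si](C)(C)C(C)(C)C)c1C(Cl)=O | intermediate
25 | (7S)-3-[(1E)-3-acetoxyprop-1-en-1-yl]-7-methyl-6,8-dioxo-7,8-dihydro-6H-isochromen-7-yl 2,4-bis[(tert-butyldimethylsilyl)oxy]-6-methylbenzoate | CC(=O)OC/C=C/C1=CC2=CC(=O)[C@](C)(OC(=O)c3c(C)cc(O[Si](C)(C)C(C)(C)C)cc3O[Si](C)(C)C(C)(C)C)C(=O)C2=CO1 | intermediate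
26 | (7S)-3-[(1E)-3-acetoxyprop-1-en-1-yl]-7-methyl-6,8-dioxo-7,8-dihydro-6H-isochromen-7-yl 2,4-dihydroxy-6-methylbenzoate | CC(=O)OC/C=C/C1=CC2=CC(=O)[C@](C)(OC(=O)c3c(C)cc(O)cc3O)C(=O)C2=CO1 | target

**Totals**
Total step count: 12.
Longest linear sequence: 10 steps (steps 2, 3, 4, 5, 6, 7, 8, 9, 11, 12).

**Steps most likely to fail**

1. Step 6 (Proposed new method). What may go wrong: O-acylation of the dioxolanone enolate instead of C-acylation; loss of methoxide from the dienolate (β-elimination at C-1) or formation of the non-cyclising enolate geometry, so that ring B does not close; retro-Claisen cleavage of the β-keto lactone. Fallback with known chemistry, setting out from 5 and returning at 19: ring B is taken from an aromatic precursor. Commercial 5-bromo-1,3-dimethoxy-2-methylbenzene is formylated (POCl3, DMF, Vilsmeier–Haack) to 6-bromo-2,4-dimethoxy-3-methylbenzaldehyde F1, which is demethylated (BBr3, CH2Cl2) to 6-bromo-2,4-dihydroxy-3-methylbenzaldehyde F2. Sonogashira coupling of F2 with 5 (PdCl2(PPh3)2, CuI, Et3N) should give 6-{(3E)-5-[(tert-butyldimethylsilyl)oxy]pent-3-en-1-yn-1-yl}-2,4-dihydroxy-3-methylbenzaldehyde F3. Copper-mediated enantioselective oxidative dearomatisation of F3 ([Cu(MeCN)4]PF6, the sparteine enantiomer that delivers the 7S series, expected to be (+)-sparteine, O2, iPr2NEt, DMAP, CH2Cl2, low temperature) hydroxylates the methyl-bearing carbon and should give (3R)-6-{(3E)-5-[(tert-butyldimethylsilyl)oxy]pent-3-en-1-yn-1-yl}-2,3-dihydroxy-3-methyl-4-oxocyclohexa-1,5-diene-1-carbaldehyde F4. Aqueous acid (1 M HCl, THF) removes the silyl group and the route is rejoined at 19.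

2. Step 11. What may go wrong: acyl transfer between the doubly ortho-substituted aroyl chloride and the tertiary alcohol is slow, and base-induced degradation of the azaphilone (for example α-ketol rearrangement) takes over. Fallback, setting out from 22 and 21 and returning at 26: the acid is delivered as a cyclic acyl acetal and the alcohol is used as its alkoxide. Orsellinic acid 22 is converted (acetone, trifluoroacetic anhydride, trifluoroacetic acid) into 7-hydroxy-2,2,5-trimethyl-4H-1,3-benzodioxin-4-one F5, and the free phenol is silylated (TBSCl, imidazole) to 7-[(tert-butyldimethylsilyl)oxy]-2,2,5-trimethyl-4H-1,3-benzodioxin-4-one F6. The sodium alkoxide of 21 (NaN(SiMe3)2, 1.0 equiv, THF, −78 to 0 °C) should open F6 at the lactone carbonyl with loss of acetone (transesterification of a benzodioxinone) to give (7S)-3-[(1E)-3-acetoxyprop-1-en-1-yl]-7-methyl-6,8-dioxo-7,8-dihydro-6H-isochromen-7-yl 4-[(tert-butyldimethylsilyl)oxy]-2-hydroxy-6-methylbenzoate F7. Desilylation of F7 (HF·pyridine) gives 26.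

3. Step 4. What may go wrong: proton transfer from the methyl ketone to the ester enolate, β-elimination of methoxide from enolate 10, or retro-aldol cleavage of aldolate 11 before it is acetylated. Fallback, setting out from 5 and returning at 13: the C-4a–alkyne bond is made by cross-coupling instead. Methyl acetoacetate is converted by Vilsmeier–Haack chloroformylation (POCl3, DMF) into methyl (2E)-3-chloro-2-formylbut-2-enoate F8. Sonogashira coupling of F8 with 5 (PdCl2(PPh3)2, CuI, Et3N, THF) should give methyl (2E,6E)-7-[(tert-butyldimethylsilyl)oxy]-2-formyl-3-methylhepta-2,6-dien-4-ynoate F9. Acetalisation of F9 (HC(OMe)3, pyridinium p-toluenesulfonate cat.) gives 13.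

**Further compounds**
F1 | step 6 | 6-bromo-2,4-dimethoxy-3-methylbenzaldehyde | O=Cc1c(Br)cc(OC)c(C)c1OC
F2 | step 6 | 6-bromo-2,4-dihydroxy-3-methylbenzaldehyde | O=Cc1c(Br)cc(O)c(C)c1O
F3 | step 6 | 6-{(3E)-5-[(tert-butyldimethylsilyl)oxy]pent-3-en-1-yn-1-yl}-2,4-dihydroxy-3-methylbenzaldehyde | O=Cc1c(C#C/C=C/CO[Si](C)(C)C(C)(C)C)cc(O)c(C)c1O
F4 | step 6 | (3R)-6-{(3E)-5-[(tert-butyldimethylsilyl)oxy]pent-3-en-1-yn-1-yl}-2,3-dihydroxy-3-methyl-4-oxocyclohexa-1,5-diene-1-carbaldehyde | O=CC1=C(O)[C@@](C)(O)C(=O)C=C1C#C/C=C/CO[Si](C)(C)C(C)(C)C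
F5 | step 11 | 7-hydroxy-2,2,5-trimethyl-4H-1,3-benzodioxin-4-one | Cc1cc(O)cc2OC(C)(C)OC(=O)c12
F6 | step 11 | 7-[(tert-butyldimethylsilyl)oxy]-2,2,5-trimethyl-4H-1,3-benzodioxin-4-one | Cc1cc(O[Si](C)(C)C(C)(C)C)cc2OC(C)(C)OC(=O)c12
F7 | step 11 | (7S)-3-[(1E)-3-acetoxyprop-1-en-1-yl]-7-methyl-6,8-dioxo-7,8-dihydro-6H-isochromen-7-yl 4-[(tert-butyldimethylsilyl)oxy]-2-hydroxy-6-methylbenzoate | CC(=O)OC/C=C/C1=CC2=CC(=O)[C@](C)(OC(=O)c3c(C)cc(O[Si](C)(C)C(C)(C)C)cc3O)C(=O)C2=CO1
F8 | step 4 | methyl (2E)-3-chloro-2-formylbut-2-enoate | COC(=O)/C(C=O)=C(\C)Cl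
F9 | step 4 | methyl (2E,6E)-7-[(tert-butyldimethylsilyl)oxy]-2-formyl-3-methylhepta-2,6-dien-4-ynoate | COC(=O)/C(C=O)=C(\C)C#C/C=C/CO[Si](C)(C)C(C)(C)C
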